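**Retrosynthetic overview**
- The target is reached by global O-demethylation of its hexamethyl ether. The bromine is carried from the first step on ring C (the bromo ring); ring B is the middle ring and ring A the terminal triol ring.
- Both diaryl ether C–O bonds are cut at the oxygen-flanked ("central") carbon of rings B and A. Each is made by O–H insertion of a phenol into the quinoid carbene from one reagent, 4-diazo-3,5-dimethoxycyclohexa-2,5-dien-1-one. Each insertion unveils a new para-phenol that is the nucleophile for the next one.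
- The diazo reagent comes from 2,6-dimethoxy-1,4-benzoquinone; the ring C phenol comes from 2-bromo-1,3-dimethoxybenzene by C–H borylation/oxidation.
- No ring is built. The three purchased benzene rings are joined in the order C → B → A.

Assumption: the target has no stereocentre (it is achiral), so there is no configuration to set or protect; compounds 1 and 4 and all reagents are catalogue chemicals.

**Route**

Step 1
Reactants: 1 2-bromo-1,3-dimethoxybenzene
Product: 3 4-bromo-3,5-dimethoxyphenol, via arylboronate 2 (not isolated)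
Conditions: [Ir(OMe)(cod)]2 (1.5 mol%), dtbpy (3 mol%), HBpin (1.5 equiv), THF, 80 °C; then Oxone (1.1 equiv), acetone/H2O, rt
Reagents that add atoms: pinacolborane, CC1(C)OBOC1(C)C (its boron stays only in 2); potassium peroxymonosulfate (Oxone), [K+].[O-]S(=O)(=O)OO (the phenol oxygen of 3)
Why: Sterically controlled Ir-catalysed C–H borylation takes the only C–H with no ortho substituent (C5, para to Br) and tolerates the aryl bromide, and ipso-oxidation of the C–B bond in the same pot gives the phenol (one-pot C–H borylation/oxidation).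

Step 2
Reactants: 4 2,6-dimethoxy-1,4-benzoquinone
Product: 6 4-diazo-3,5-dimethoxycyclohexa-2,5-dien-1-one, via quinone tosylhydrazone 5 (not isolated)
Conditions: TsNHNH2 (1.05 equiv), cat. HCl, MeOH, 0 °C to rt; then basic Al2O3, CH2Cl2, 0 °C, dark
Reagents that add atoms: p-toluenesulfonyl hydrazide, Cc1ccc(cc1)S(=O)(=O)NN
Why: The hydrazide condenses at C1, the ketone-like carbonyl (C4=O is a doubly vinylogous ester and deactivated), and base then expels sulfinate from the hydrazone (Bamford–Stevens-type elimination, the standard quinone-to-quinone-diazide preparation), driven by the aromatic diazonium-phenolate character of 6.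

Step 3
Reactants: 3 4-bromo-3,5-dimethoxyphenol; 6 4-diazo-3,5-dimethoxycyclohexa-2,5-dien-1-one
Product: 7 4-(4-bromo-3,5-dimethoxyphenoxy)-3,5-dimethoxyphenol
Conditions: Rh2(esp)2 (1 mol%), 3 (3 equiv, excess recovered), 6 added over 4 h, 4 Å MS, DCE, 60 °C, dark
Reagents that add atoms: none
Why: Proposed new method: Rh(II) takes N2 from 6 to give a quinoid carbene that acts as a 2,6-dimethoxy-4-oxidophenyl cation equivalent; the phenol oxygen of 3 attacks the carbene carbon (the two flanking OMe groups shield it against C–C attack by the arene carbons, and Rh(II) favours X–H over C–H insertion), and proton transfer/tautomerisation aromatises the ring irreversibly to the diaryl ether with a new para-OH; the closest known reaction type is Rh(II)-carbenoid O–H insertion of diazocarbonyl compounds into phenols and of quinone diazides into alcohols, here untested for a di-ortho-alkoxy p-quinone diazide with a phenol partner. Any double insertion in this step gives 8, which is on the route.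

Step 4
Reactants: 7 4-(4-bromo-3,5-dimethoxyphenoxy)-3,5-dimethoxyphenol; 6 4-diazo-3,5-dimethoxycyclohexa-2,5-dien-1-one
Product: 8 4-[4-(4-bromo-3,5-dimethoxyphenoxy)-3,5-dimethoxyphenoxy]-3,5-dimethoxyphenol
Conditions: Rh2(esp)2 (2 mol%), 7 (2 equiv, unreacted part recovered and recycled), 6 added over 6 h, 4 Å MS, DCE, 60 °C, dark
Reagents that add atoms: none
Why: Proposed new method: second use of the same Rh(II) quinoid-carbene O–H insertion, now into the unhindered para-phenol of 7, forging the ring A–O–ring B bond at the oxygen-flanked carbon that Ullmann-type couplings handle poorly; because 8 carries the same kind of phenol, 7 is kept in excess and 6 is added slowly to hold chain extension down; the closest known reaction type is Rh(II)-carbenoid O–H insertion into phenols.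

Step 5
Reactants: 8 4-[4-(4-bromo-3,5-dimethoxyphenoxy)-3,5-dimethoxyphenoxy]-3,5-dimethoxyphenol
Product: 9 2-[4-(4-bromo-3,5-dihydroxyphenoxy)-3,5-dihydroxyphenoxy]benzene-1,3,5-triol
Conditions: BBr3 (14 equiv), CH2Cl2, −78 °C to rt, 18 h, Ar; MeOH/H2O quench at 0 °C; C18 or Sephadex LH-20 with degassed solvents
Reagents that add atoms: none
Why: Lewis-acid cleavage of all six aryl methyl ethers (BBr3 O-demethylation) leaves diaryl ether C–O bonds and the aryl bromide intact.

**Compound list**
1 | 2-bromo-1,3-dimethoxybenzene | COc1cccc(OC)c1Br | starting material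
2 | 2-(4-bromo-3,5-dimethoxyphenyl)-4,4,5,5-tetramethyl-1,3,2-dioxaborolane | COc1cc(cc(OC)c1Br)B1OC(C)(C)C(C)(C)O1 | intermediate
3 | 4-bromo-3,5-dimethoxyphenol | COc1cc(O)cc(OC)c1Br | intermediate
4 | 2,6-dimethoxy-1,4-benzoquinone | COC1=CC(=O)C=C(OC)C1=O | starting material
5 | N'-(2,6-dimethoxy-4-oxocyclohexa-2,5-dien-1-ylidene)-4-methylbenzenesulfonohydrazide | COC1=CC(=O)C=C(OC)C1=NNS(=O)(=O)c1ccc(C)cc1 | intermediate
6 | 4-diazo-3,5-dimethoxycyclohexa-2,5-dien-1-one | COC1=CC(=O)C=C(OC)C1=[N+]=[N-] | intermediate
7 | 4-(4-bromo-3,5-dimethoxyphenoxy)-3,5-dimethoxyphenol | COc1cc(O)cc(OC)c1Oc1cc(OC)c(Br)c(OC)c1 | intermediate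
8 | 4-[4-(4-bromo-3,5-dimethoxyphenoxy)-3,5-dimethoxyphenoxy]-3,5-dimethoxyphenol | COc1cc(O)cc(OC)c1Oc1cc(OC)c(Oc2cc(OC)c(Br)c(OC)c2)c(OC)c1 | intermediate
9 | 2-[4-(4-bromo-3,5-dihydroxyphenoxy)-3,5-dihydroxyphenoxy]benzene-1,3,5-triol | Oc1cc(O)c(Oc2cc(O)c(Oc3cc(O)c(Br)c(O)c3)c(O)c2)c(O)c1 | target

**Totals**
Total step count: 5. Longest linear sequence: 4 (steps 1, 3, 4, 5 from 1; equally steps 2, 3, 4, 5 from 4).

**Three steps most likely to fail, with fallbacks**

Step 3 (proposed new O–H insertion). Risks are slow carbenoid formation at the OMe-flanked diazo carbon, C-arylation of the electron-rich ring of 3, and capture of the carbene by traces of water. The fallback is known chemistry and sets out from 2, isolated after the borylation half of step 1 instead of being oxidised. NaIO4 in aqueous HCl/THF frees (4-bromo-3,5-dimethoxyphenyl)boronic acid F1. Chan–Lam–Evans coupling of F1 with purchased syringaldehyde (4-hydroxy-3,5-dimethoxybenzaldehyde; Cu(OAc)2, pyridine, 4 Å MS, air, CH2Cl2, rt) gives 4-(4-bromo-3,5-dimethoxyphenoxy)-3,5-dimethoxybenzaldehyde F2, with the aryl bromide untouched. Baeyer–Villiger oxidation with mCPBA gives 4-(4-bromo-3,5-dimethoxyphenoxy)-3,5-dimethoxyphenyl formate F3, and KOH in MeOH/H2O hydrolyses it to 7, where the route is rejoined.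

Step 4 (second use of the new insertion). The added risk is chain extension, since product 8 is as good a phenol as 7, so a statistical mixture is the likely failure. The fallback is known chemistry and sets out from 7. Ullmann ether coupling with purchased 2-iodo-1,3,5-trimethoxybenzene (CuI, picolinic acid, K3PO4, DMSO, 90 °C) gives 2-bromo-5-[2,6-dimethoxy-4-(2,4,6-trimethoxyphenoxy)phenoxy]-1,3-dimethoxybenzene F4; the C–I bond reacts well ahead of the doubly flanked C–Br bond, and there is no free phenol left to over-react. F4 is demethylated with BBr3 as in step 5 (seven ethers) and the route is rejoined at 9, bypassing 8.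

Step 5 (global demethylation). The free heptaphenol is air-sensitive and hard to purify, and partial cleavage is possible. The fallback sets out from 8. After the BBr3 cleavage the crude phenol is not isolated but peracetylated (Ac2O, pyridine, cat. DMAP) to 2-[4-(3,5-diacetoxy-4-bromophenoxy)-3,5-diacetoxyphenoxy]benzene-1,3,5-triyl triacetate F5, which is stable and is purified on silica. Acid methanolysis (cat. AcCl in degassed MeOH, rt, Ar) then releases 9.

**Further compounds**
F1 | step 3 | (4-bromo-3,5-dimethoxyphenyl)boronic acid | COc1cc(cc(OC)c1Br)B(O)O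
F2 | step 3 | 4-(4-bromo-3,5-dimethoxyphenoxy)-3,5-dimethoxybenzaldehyde | COc1cc(C=O)cc(OC)c1Oc1cc(OC)c(Br)c(OC)c1
F3 | step 3 | 4-(4-bromo-3,5-dimethoxyphenoxy)-3,5-dimethoxyphenyl formate | COc1cc(OC=O)cc(OC)c1Oc1cc(OC)c(Br)c(OC)c1
F4 | step 4 | 2-bromo-5-[2,6-dimethoxy-4-(2,4,6-trimethoxyphenoxy)phenoxy]-1,3-dimethoxybenzene | COc1cc(OC)c(Oc2cc(OC)c(Oc3cc(OC)c(Br)c(OC)c3)c(OC)c2)c(OC)c1
F5 | step 5 | 2-[4-(3,5-diacetoxy-4-bromophenoxy)-3,5-diacetoxyphenoxy]benzene-1,3,5-triyl triacetate | CC(=O)Oc1cc(OC(C)=O)c(Oc2cc(OC(C)=O)c(Oc3cc(OC(C)=O)c(Br)c(OC(C)=O)c3)c(OC(C)=O)c2)c(OC(C)=O)c1
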